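**Strategy.** The hydroazulene is cut at the fusion bond C3a–C8a and at C1–C2 and C2–C3, which turns the cyclopentane ring (C1, C2, C3, C3a, C8a) with its quaternary C8a into a cyclopentenone retron (C2=O, C3=C3a). One cobalt-mediated Pauson–Khand reaction of the isopropyl alkyne C3≡C3a, the isopropenyl group C8a=C1 and CO forms these three bonds, closes this ring and the cycloheptene ring together, and sets C8a from the C8 carbinol. The substrate is an acyclic (S,Z)-dienyne. Its C6=C7 geometry comes from a stereospecific hydroalumination–coupling sequence and its C8 configuration from a kinetic resolution; C8 carries a bulky triisopropylsilyl ether to sharpen the facial bias.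

Key step: step 8

Remark: hydroazulene numbering of the target is used for all intermediates; the target is taken as (3R,3aS,8S,8aR), with the C8 oxygen, the C8a methyl, the C3a hydroxyl and the C3 isopropyl group all on one face.

Step 1
Reactants: 1 3-methylbut-1-yne; 2 oxirane
Product: 4 6-methylhept-3-yn-1-ol, via lithium 3-methylbut-1-yn-1-ide 3 (not isolated)
Conditions: n-BuLi, THF, −78 °C; oxirane, DMPU, −78 °C → rt; aq. NH4Cl
Reagents that add atoms: none
Why: Deprotonation gives the lithium acetylide, which opens oxirane by SN2 attack (acetylide–epoxide opening).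

Step 2
Reactants: 4 6-methylhept-3-yn-1-ol
Product: 5 1-iodo-6-methylhept-3-yne
Conditions: I2, PPh3, imidazole, CH2Cl2, 0 °C → rt
Reagents that add atoms: iodine, II
Why: Appel-type iodination converts the primary alcohol into the iodide and leaves the internal alkyne alone.

Step 3
Reactants: 6 2-methylprop-2-enal (methacrolein); 7 bromo(prop-1-yn-1-yl)magnesium
Product: 8 rac-2-methylhex-1-en-4-yn-3-ol
Conditions: THF, −78 → 0 °C; aq. NH4Cl
Reagents that add atoms: none
Why: 1,2-Addition of the alkynyl Grignard reagent to the enal gives the racemic carbinol that becomes C8.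

Step 4
Reactants: 8 rac-2-methylhex-1-en-4-yn-3-ol
Product: 9 (R)-2-methylhex-1-en-4-yn-3-ol
Conditions: Ti(OiPr)4 (0.1 equiv), D-(−)-diisopropyl tartrate (0.15 equiv), t-BuOOH (0.6 equiv), 4 Å molecular sieves, CH2Cl2, −20 °C
Reagents that add atoms: none
Why: Sharpless kinetic resolution; with the D-(−)-tartrate the isopropenyl group of the (S)-alcohol should be epoxidised much faster, so the (R)-alcohol, which maps onto C8 S of the target, is left behind (at most half of 8).

Step 5
Reactants: 9 (R)-2-methylhex-1-en-4-yn-3-ol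
Product: 11 (3S,4Z)-5-iodo-2-methylhexa-1,4-dien-3-ol, via cyclic alkenylalanate 10 (not isolated)
Conditions: NaAlH2(OCH2CH2OCH3)2 (Red-Al), THF, 0 °C → rt; EtOAc; I2, −78 → 0 °C; aq. Rochelle salt, Na2S2O3
Reagents that add atoms: iodine, II
Why: Hydroxyl-directed trans-hydroalumination puts aluminium on the distal alkyne carbon in a five-membered alanate, and iodinolysis with retention gives the (Z)-iodoalkene that fixes the C6=C7 geometry; the stereocentre is untouched (its descriptor changes only through the priority rules).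

Step 6
Reactants: 11 (3S,4Z)-5-iodo-2-methylhexa-1,4-dien-3-ol
Product: 12 (3S,4Z)-5-iodo-2-methyl-3-{[tri(propan-2-yl)silyl]oxy}hexa-1,4-diene
Conditions: iPr3SiOTf, 2,6-lutidine, CH2Cl2, −78 → 0 °C
Reagents that add atoms: triisopropylsilyl trifluoromethanesulfonate, CC(C)[Si](OS(=O)(=O)C(F)(F)F)(C(C)C)C(C)C
Why: Silylation of the secondary alcohol with a silyl triflate and a hindered pyridine base is reliable even at a crowded carbinol.

Step 7
Reactants: 5 1-iodo-6-methylhept-3-yne; 12 (3S,4Z)-5-iodo-2-methyl-3-{[tri(propan-2-yl)silyl]oxy}hexa-1,4-diene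
Product: 14 (3S,4Z)-2,5,10-trimethyl-3-{[tri(propan-2-yl)silyl]oxy}undeca-1,4-dien-8-yne, via alkylzinc iodide 13 (not isolated)
Conditions: 5, Zn dust, LiCl, THF, 40 °C; then 12, Pd(PPh3)4 (5 mol %), THF, 50 °C
Reagents that add atoms: none
Why: Zinc insertion into the primary iodide and Negishi coupling with the alkenyl iodide proceed with retention of alkene geometry, so the chain (C5) ends cis to C8.

Step 8
Reactants: 14 (3S,4Z)-2,5,10-trimethyl-3-{[tri(propan-2-yl)silyl]oxy}undeca-1,4-dien-8-yne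
Product: 16 (8S,8aS)-6,8a-dimethyl-3-(propan-2-yl)-8-{[tri(propan-2-yl)silyl]oxy}-4,5,8,8a-tetrahydroazulen-2(1H)-one (C8 oxygen cis to the C8a methyl), via hexacarbonyldicobalt alkyne complex 15 (not isolated)
Conditions: Co2(CO)8 (1.1 equiv), CH2Cl2, rt; then tetramethylthiourea, toluene, 80 °C, CO (1 atm)
Reagents that add atoms: carbon monoxide (from Co2(CO)8 and the CO atmosphere), [C-]#[O+]
Why: The alkyne is bound as its Co2(CO)6 complex; loss of CO, helped by the thiourea, lets the isopropenyl group coordinate and insert with formation of C3a–C8a, after which CO insertion (C1–C2) and reductive elimination (C2–C3) release the enone. This is an intramolecular Pauson–Khand reaction in its demanding variant, closing a seven-membered tether ring through a cis-alkene tether. The cyclopentenone (C1, C2, C3, C3a, C8a) closes as the [2+2+1] ring, and the cycloheptene (C3a through C8 to C8a) closes in the same insertion as the tether ring, by attack on the internal carbon of the 1,1-disubstituted alkene. The only new stereocentre, quaternary C8a, is controlled by C8: the silyloxy group should lie pseudo-equatorial on the developing cycloheptene, turned away from the cobalt-bound C1, which puts the C8a methyl cis to the C8 oxygen. The step needs chemoselectivity for the isopropenyl group and this facial selectivity; the first is secured because the C6=C7 alkene could only give a cyclobutane, the second rests on the bulky silyl ether and on the Z-alkene, whose allylic strain keeps C8–H in the alkene plane and the isopropenyl group out of it.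

Step 9
Reactants: 16 (8S,8aS)-enone
Product: 17 (3R,3aR,8S,8aR)-3,3a-epoxy-6,8a-dimethyl-3-(propan-2-yl)-8-{[tri(propan-2-yl)silyl]oxy}-3,3a,4,5,8,8a-hexahydroazulen-2(1H)-one (oxirane oxygen cis to the C8a methyl)
Conditions: H2O2 (30 % aq.), NaOH, MeOH–THF, 0 °C → rt
Reagents that add atoms: hydrogen peroxide, OO
Why: Weitz–Scheffer epoxidation; hydroperoxide should add to C3a from the face of the C8a methyl, because the other face is covered by C8 and the seven-membered ring, which sets C3a, and the isolated C6=C7 alkene is inert to a nucleophilic oxidant.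

Step 10
Reactants: 17 epoxy ketone
Product: 18 (3R,3aS,8S,8aR)-3a-hydroxy-6,8a-dimethyl-3-(propan-2-yl)-8-{[tri(propan-2-yl)silyl]oxy}-3,3a,4,5,8,8a-hexahydroazulen-2(1H)-one
Conditions: SmI2 (2.5 equiv), THF–MeOH, −78 °C; pH 7 buffer
Reagents that add atoms: none
Why: Reductive opening of the α,β-epoxy ketone (ketyl, cleavage of C3–O, second electron transfer) keeps the C3a–O bond and avoids retro-aldol and dehydration at low temperature; C3 is set by protonation of the samarium enolate, expected opposite the samarium-bound C3a oxygen, which puts isopropyl cis to the hydroxyl, also the more stable arrangement.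

Step 11
Reactants: 18 hydroxy ketone
Product: 19 tosylhydrazone of 18 at C2 (stereocentres as in 18; C=N geometry immaterial)
Conditions: TsNHNH2 (1.5 equiv), MeOH, 45 °C
Reagents that add atoms: 4-methylbenzenesulfonohydrazide, Cc1ccc(cc1)S(=O)(=O)NN
Why: Neutral condensation of the ketone with tosylhydrazide spares the β-hydroxyl, the silyl ether and C3.

Step 12
Reactants: 19 tosylhydrazone
Product: 21 (3R,3aS,8S,8aR)-6,8a-dimethyl-3-(propan-2-yl)-8-{[tri(propan-2-yl)silyl]oxy}-2,3,4,5,8,8a-hexahydroazulen-3a(1H)-ol, via N-boryl tosylhydrazine 20 (not isolated)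
Conditions: catecholborane (3 equiv), CHCl3, 0 °C → rt; then NaOAc·3H2O, 60 °C
Reagents that add atoms: none
Why: Catecholborane reduces the C=N bond and acetate-induced loss of sulfinate gives a diazene that expels N2 to leave the C2 methylene (tosylhydrazone reduction of the Caglioti type), mild enough for the tertiary alcohol, the alkene and C3.

Step 13
Reactants: 21 silyl ether
Product: 22 (3R,3aS,8S,8aR)-6,8a-dimethyl-3-(propan-2-yl)-1,2,3,4,5,8-hexahydroazulene-3a,8(8aH)-diol
Conditions: Bu4NF, THF, 40 °C; aq. NH4Cl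
Reagents that add atoms: none
Why: Fluoride cleaves the silyl ether and frees the C8 hydroxyl.

Step 14
Reactants: 22 diol; 23 4-methoxybenzoyl chloride
Product: 24 (3R,3aS,8S,8aR)-3a-hydroxy-6,8a-dimethyl-3-(propan-2-yl)-1,2,3,3a,4,5,8,8a-octahydroazulen-8-yl 4-methoxybenzoate
Conditions: Et3N, DMAP (0.2 equiv), CH2Cl2, 0 °C → rt
Reagents that add atoms: none
Why: DMAP-catalysed acylation should occur only at the secondary allylic C8 hydroxyl, the tertiary C3a hydroxyl being too hindered.

**Compound list**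

1 | 3-methylbut-1-yne | CC(C)C#C | starting material
2 | oxirane | C1CO1 | starting material
3 | lithium 3-methylbut-1-yn-1-ide | CC(C)C#C[Li] | intermediate (not isolated)
4 | 6-methylhept-3-yn-1-ol | CC(C)C#CCCO | intermediate
5 | 1-iodo-6-methylhept-3-yne | CC(C)C#CCCI | intermediate
6 | 2-methylprop-2-enal | CC(=C)C=O | starting material
7 | bromo(prop-1-yn-1-yl)magnesium | CC#C[Mg]Br | starting material
8 | rac-2-methylhex-1-en-4-yn-3-ol | CC#CC(O)C(C)=C | intermediate
9 | (R)-2-methylhex-1-en-4-yn-3-ol | CC#C[C@H](O)C(C)=C | intermediate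
10 | sodium cyclic (Z)-alkenylalanate of 9 (1,2-oxaluminole ring, aluminium on the methyl-bearing carbon) | [Na+].COCCO[Al-]1(OCCOC)O[C@H](C(C)=C)C=C1C | intermediate (not isolated)
11 | (3S,4Z)-5-iodo-2-methylhexa-1,4-dien-3-ol | C/C(I)=C/[C@H](O)C(C)=C | intermediate
12 | (3S,4Z)-5-iodo-2-methyl-3-{[tri(propan-2-yl)silyl]oxy}hexa-1,4-diene | C/C(I)=C/[C@H](O[Si](C(C)C)(C(C)C)C(C)C)C(C)=C | intermediate
13 | iodo(6-methylhept-3-yn-1-yl)zinc | CC(C)C#CCC[Zn]I | intermediate (not isolated)
14 | (3S,4Z)-2,5,10-trimethyl-3-{[tri(propan-2-yl)silyl]oxy}undeca-1,4-dien-8-yne | CC(C)C#CCC/C(C)=C\[C@H](O[Si](C(C)C)(C(C)C)C(C)C)C(C)=C | intermediate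
15 | hexacarbonyldicobalt complex of the alkyne of 14 | CC(C)C12[Co]3(=C=O)(=C=O)(=C=O)[Co]1(=C=O)(=C=O)(=C=O)C23CC/C(C)=C\[C@H](O[Si](C(C)C)(C(C)C)C(C)C)C(C)=C | intermediate (not isolated)
16 | (8S,8aS)-6,8a-dimethyl-3-(propan-2-yl)-8-{[tri(propan-2-yl)silyl]oxy}-4,5,8,8a-tetrahydroazulen-2(1H)-one | CC(C)[Si](C(C)C)(C(C)C)O[C@H]1C=C(C)CCC2=C(C(C)C)C(=O)C[C@]12C | intermediate
17 | (3R,3aR,8S,8aR)-3,3a-epoxy ketone, oxirane oxygen cis to the C8a methyl | CC(C)[Si](C(C)C)(C(C)C)O[C@H]1C=C(C)CC[C@@]23O[C@@]3(C(C)C)C(=O)C[C@]12C | intermediate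
18 | (3R,3aS,8S,8aR)-3a-hydroxy-6,8a-dimethyl-3-(propan-2-yl)-8-{[tri(propan-2-yl)silyl]oxy}-3,3a,4,5,8,8a-hexahydroazulen-2(1H)-one | CC(C)[Si](C(C)C)(C(C)C)O[C@H]1C=C(C)CC[C@]2(O)[C@@H](C(C)C)C(=O)C[C@]12C | intermediate
19 | tosylhydrazone of 18 | CC(C)[Si](C(C)C)(C(C)C)O[C@H]1C=C(C)CC[C@]2(O)[C@@H](C(C)C)C(=NNS(=O)(=O)c3ccc(C)cc3)C[C@]12C | intermediate
20 | N-(1,3,2-benzodioxaborol-2-yl) tosylhydrazine from 19 (C2 epimers) | CC(C)[Si](C(C)C)(C(C)C)O[C@H]1C=C(C)CC[C@]2(O)[C@@H](C(C)C)C(N(B3Oc4ccccc4O3)NS(=O)(=O)c3ccc(C)cc3)C[C@]12C | intermediate (not isolated)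
21 | (3R,3aS,8S,8aR)-6,8a-dimethyl-3-(propan-2-yl)-8-{[tri(propan-2-yl)silyl]oxy}-2,3,4,5,8,8a-hexahydroazulen-3a(1H)-ol | CC(C)[Si](C(C)C)(C(C)C)O[C@H]1C=C(C)CC[C@]2(O)[C@@H](C(C)C)CC[C@]12C | intermediate
22 | (3R,3aS,8S,8aR)-6,8a-dimethyl-3-(propan-2-yl)-1,2,3,4,5,8-hexahydroazulene-3a,8(8aH)-diol | O[C@H]1C=C(C)CC[C@]2(O)[C@@H](C(C)C)CC[C@]12C | intermediate
23 | 4-methoxybenzoyl chloride | COc1ccc(cc1)C(Cl)=O | starting material
24 | (3R,3aS,8S,8aR)-3a-hydroxy-6,8a-dimethyl-3-(propan-2-yl)-1,2,3,3a,4,5,8,8a-octahydroazulen-8-yl 4-methoxybenzoate | COc1ccc(C(=O)O[C@H]2C=C(C)CC[C@]3(O)[C@@H](C(C)C)CC[C@]23C)cc1 | target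

**Step count.** Total: 14 steps. Longest linear sequence: 12 steps (steps 3 to 14).

**Steps most likely to fail**

Step 8. The slow insertion of the 1,1-disubstituted alkene may occur on the face that puts the C8a methyl trans to the C8 oxygen. Fallback: C8 is then used only to set C8a and is inverted afterwards. The fallback sets out from 8 and comes back at 16.
- Resolution with L-(+)-diisopropyl tartrate under the step 4 conditions leaves (S)-2-methylhex-1-en-4-yn-3-ol F1.
- Red-Al and iodine give, through the enantiomeric cyclic alkenylalanate F2, (3R,4Z)-5-iodo-2-methylhexa-1,4-dien-3-ol F3.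
- Silylation gives the (3R,4Z)-triisopropylsilyl ether F4, and coupling with 13 gives the (3R,4Z)-dienyne F5.
- Its hexacarbonyldicobalt complex F6 should then cyclise to the (8R,8aS)-enone F7, which has the C8a configuration of 16.
- Bu4NF frees the (8R,8aS)-hydroxy enone F8.
- A Mitsunobu reaction (4-nitrobenzoic acid, PPh3, diisopropyl azodicarboxylate, THF) inverts C8 to the (8S,8aS)-4-nitrobenzoate F9.
- K2CO3 in MeOH gives the (8S,8aS)-hydroxy enone F10, and silylation as in step 6 returns 16.

Step 10. The samarium enolate may be protonated from the face of the C3a oxygen, which leaves isopropyl trans to the hydroxyl. Fallback: thermodynamic in place of kinetic control. The (3S,3aS,8S,8aR)-hydroxy ketone F11 formed from 17 is equilibrated through its enolate with NaOMe in MeOH at 0 °C. This should favour 18, where isopropyl sits on the convex face away from C4. Any enone 16 formed by loss of water goes back into step 9.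

Step 9. Conjugate addition of hydroperoxide to the tetrasubstituted enone, at a β-carbon next to the quaternary centre, may be too slow. Fallback: electrophilic epoxidation of the electron-rich alkene after 1,2-reduction. The fallback sets out from 16 and comes back at 17.
- Luche reduction (NaBH4, CeCl3·7H2O, MeOH, −40 °C), with hydride expected from the methyl face, gives the (2R,8S,8aS)-allylic alcohol F12.
- Ac2O, pyridine and DMAP give the acetate F13.
- m-Chloroperbenzoic acid (1 equiv, NaHCO3, CH2Cl2, −20 °C) should attack the tetrasubstituted alkene first, opposite the acetoxy group and the seven-membered ring, to give the epoxy acetate F14.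
- K2CO3 in MeOH gives the epoxy alcohol F15, and Dess–Martin periodinane returns 17.

**Further compounds**

F1 | step 8 | (S)-2-methylhex-1-en-4-yn-3-ol | CC#C[C@@H](O)C(C)=C
F2 | step 8 | enantiomeric cyclic alkenylalanate (sodium salt) | [Na+].COCCO[Al-]1(OCCOC)O[C@@H](C(C)=C)C=C1C
F3 | step 8 | (3R,4Z)-5-iodo-2-methylhexa-1,4-dien-3-ol | C/C(I)=C/[C@@H](O)C(C)=C
F4 | step 8 | (3R,4Z)-triisopropylsilyl ether | C/C(I)=C/[C@@H](O[Si](C(C)C)(C(C)C)C(C)C)C(C)=C
F5 | step 8 | (3R,4Z)-dienyne | CC(C)C#CCC/C(C)=C\[C@@H](O[Si](C(C)C)(C(C)C)C(C)C)C(C)=C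
F6 | step 8 | hexacarbonyldicobalt complex of F5 | CC(C)C12[Co]3(=C=O)(=C=O)(=C=O)[Co]1(=C=O)(=C=O)(=C=O)C23CC/C(C)=C\[C@@H](O[Si](C(C)C)(C(C)C)C(C)C)C(C)=C
F7 | step 8 | (8R,8aS)-enone | CC(C)[Si](C(C)C)(C(C)C)O[C@@H]1C=C(C)CCC2=C(C(C)C)C(=O)C[C@]12C
F8 | step 8 | (8R,8aS)-hydroxy enone | O[C@@H]1C=C(C)CCC2=C(C(C)C)C(=O)C[C@]12C
F9 | step 8 | (8S,8aS)-4-nitrobenzoate | O=C(O[C@H]1C=C(C)CCC2=C(C(C)C)C(=O)C[C@]12C)c1ccc(cc1)[N+](=O)[O-]
F10 | step 8 | (8S,8aS)-hydroxy enone | O[C@H]1C=C(C)CCC2=C(C(C)C)C(=O)C[C@]12C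
F11 | step 10 | (3S,3aS,8S,8aR)-hydroxy ketone (C3 epimer of 18) | CC(C)[Si](C(C)C)(C(C)C)O[C@H]1C=C(C)CC[C@]2(O)[C@H](C(C)C)C(=O)C[C@]12C
F12 | step 9 | (2R,8S,8aS)-allylic alcohol (C2 hydroxyl trans to the C8a methyl) | CC(C)[Si](C(C)C)(C(C)C)O[C@H]1C=C(C)CCC2=C(C(C)C)[C@H](O)C[C@]12C
F13 | step 9 | acetate of F12 | CC(C)[Si](C(C)C)(C(C)C)O[C@H]1C=C(C)CCC2=C(C(C)C)[C@H](OC(C)=O)C[C@]12C
F14 | step 9 | epoxy acetate (oxirane cis to the C8a methyl, acetoxy trans) | CC(C)[Si](C(C)C)(C(C)C)O[C@H]1C=C(C)CC[C@@]23O[C@@]3(C(C)C)[C@H](OC(C)=O)C[C@]12C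
F15 | step 9 | epoxy alcohol from F14 | CC(C)[Si](C(C)C)(C(C)C)O[C@H]1C=C(C)CC[C@@]23O[C@@]3(C(C)C)[C@H](O)C[C@]12C
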